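**Plan**
- Retrosynthesis: after the five benzyl ethers, the first cut is C4–C4a of the 5,7-dihydroxychromenone (apigenin) unit. This bond ties the pyranone carbonyl to a ring A carbon that is ortho/para to O1, O5 and O7, and the ring A precursor, a 3,5-dioxygenated phenoxy group, is symmetric. O1–C2 of the same ring is cut next (aryl vinyl ether from an arylpropiolate and a phenol).
- The propiolate is traced back to a formyl group (alkyne carbon, then CO2). The 8–3′ biaryl bond is cut to an 8-iodoflavone and an arylboronate. The acacetin pyranone is cut at C2–C3 and O1–C2 to a phloroacetophenone and 4-methoxybenzoyl chloride.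
- Forward: the acacetin pyranone closes first (diketone cyclodehydration), C8 is iodinated and the biaryl is joined by Suzuki coupling. The aldehyde is then grown into a propiolate, the phenol adds to form O1–C2, and the second pyranone closes last at carbon by Friedel–Crafts acylation. Global debenzylation ends the route.
- Stereochemistry: the target has no stereocentre. The only stereo element handled is the Z alkene of the cyclisation precursor, set by anti addition of the phenol across the alkyne.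

Key step: step 12

Remark: the target is drawn without a descriptor at the 8,3′-biaryl axis, so the axis is treated as stereochemically undefined and no atroposelective step is planned.

**Route**

Step 1
Reactants: 1 2,4,6-trihydroxyacetophenone
Product: 2 1-[2,4-bis(benzyloxy)-6-hydroxyphenyl]ethan-1-one
Conditions: BnBr (2.1 equiv), K2CO3, DMF, rt
Reagents that add atoms: benzyl bromide, BrCc1ccccc1
Why: Williamson etherification in which the 4-OH and one ortho OH react, while the remaining ortho OH, hydrogen-bonded to the acetyl carbonyl, is the least nucleophilic and should stay free at two equivalents of halide.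

Step 2
Reactants: 2 1-[2,4-bis(benzyloxy)-6-hydroxyphenyl]ethan-1-one; 3 4-methoxybenzoyl chloride
Product: 4 1-[2,4-bis(benzyloxy)-6-hydroxyphenyl]-3-(4-methoxyphenyl)propane-1,3-dione
Conditions: LiN(SiMe3)2 (3.2 equiv), THF, −78 → −10 °C; then 3, −78 °C → rt; aq HCl work-up
Reagents that add atoms: none
Why: Direct C-aroylation of the lithium phenoxide/enolate dianion of an o-hydroxyacetophenone, a one-flask variant of the Baker–Venkataraman route to 1,3-diketones in which the third equivalent of base stores the product as its enolate.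

Step 3
Reactants: 4 1-[2,4-bis(benzyloxy)-6-hydroxyphenyl]-3-(4-methoxyphenyl)propane-1,3-dione
Product: 5 5,7-bis(benzyloxy)-2-(4-methoxyphenyl)-4H-chromen-4-one (5,7-di-O-benzylacacetin)
Conditions: NaOAc, AcOH, 110 °C
Reagents that add atoms: none
Why: Cyclodehydration of an o-hydroxyaryl 1,3-diketone (phenol adds to the enolised aroyl carbonyl, water is lost) gives the flavone, and buffered acetic acid is chosen so that the acid-labile 5-O-benzyl ether should be kept.

Step 4
Reactants: 5 5,7-bis(benzyloxy)-2-(4-methoxyphenyl)-4H-chromen-4-one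
Product: 6 5,7-bis(benzyloxy)-8-iodo-2-(4-methoxyphenyl)-4H-chromen-4-one
Conditions: I2, CF3CO2Ag, CH2Cl2, 0 °C → rt, dark
Reagents that add atoms: iodine, II
Why: Electrophilic aromatic iodination, in which ring A is the most electron-rich arene and 5,7-dialkoxyflavones are substituted at C8 (ortho to O1 and O7, para to O5) rather than at C6 between two benzyloxy groups, while the anisyl ring is deactivated by the pyranone.

Step 5
Reactants: 7 3-bromo-4-hydroxybenzaldehyde
Product: 8 4-(benzyloxy)-3-bromobenzaldehyde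
Conditions: BnBr, K2CO3, DMF, rt
Reagents that add atoms: benzyl bromide, BrCc1ccccc1
Why: Williamson etherification of an acidic para-formyl phenol, which is routine and leaves the aldehyde and the aryl bromide untouched.

Step 6
Reactants: 8 4-(benzyloxy)-3-bromobenzaldehyde
Product: 9 4-(benzyloxy)-3-(4,4,5,5-tetramethyl-1,3,2-dioxaborolan-2-yl)benzaldehyde
Conditions: B2pin2, Pd(dppf)Cl2 (cat.), KOAc, 1,4-dioxane, 90 °C
Reagents that add atoms: bis(pinacolato)diboron, CC1(C)OB(OC1(C)C)B1OC(C)(C)C(C)(C)O1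
Why: Miyaura borylation of an aryl bromide, in which the weak base KOAc prevents Suzuki homocoupling and the aldehyde is tolerated.

Step 7
Reactants: 6 5,7-bis(benzyloxy)-8-iodo-2-(4-methoxyphenyl)-4H-chromen-4-one; 9 4-(benzyloxy)-3-(4,4,5,5-tetramethyl-1,3,2-dioxaborolan-2-yl)benzaldehyde
Product: 10 4-(benzyloxy)-3-[5,7-bis(benzyloxy)-2-(4-methoxyphenyl)-4-oxo-4H-chromen-8-yl]benzaldehyde
Conditions: Pd(OAc)2 (cat.), SPhos, K3PO4, toluene/H2O, 90 °C
Reagents that add atoms: none
Why: Suzuki–Miyaura coupling in which the bulky electron-rich biarylphosphine on zerovalent palladium should drive oxidative addition into the flanked carbon–iodine bond and reductive elimination to the tri-ortho-substituted biaryl, the same 8-iodoflavone plus ortho-alkoxyarylboronate pairing used for 8,3′-linked biflavones.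

Step 8
Reactants: 10 4-(benzyloxy)-3-[5,7-bis(benzyloxy)-2-(4-methoxyphenyl)-4-oxo-4H-chromen-8-yl]benzaldehyde
Product: 11 5,7-bis(benzyloxy)-8-[2-(benzyloxy)-5-ethynylphenyl]-2-(4-methoxyphenyl)-4H-chromen-4-one
Conditions: dimethyl (1-diazo-2-oxopropyl)phosphonate, K2CO3, MeOH/THF, 0 °C → rt
Reagents that add atoms: dimethyl (1-diazo-2-oxopropyl)phosphonate, COP(=O)(OC)C(=[N+]=[N-])C(C)=O
Why: Ohira–Bestmann variant of the Seyferth–Gilbert homologation (methanolysis to the diazomethylphosphonate anion, olefination to a diazoalkene, loss of N2 and 1,2-hydrogen shift), run under carbonate/methanol conditions that the pyranone and benzyl ethers should survive.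

Step 9
Reactants: 11 5,7-bis(benzyloxy)-8-[2-(benzyloxy)-5-ethynylphenyl]-2-(4-methoxyphenyl)-4H-chromen-4-one
Product: 13 methyl 3-{4-(benzyloxy)-3-[5,7-bis(benzyloxy)-2-(4-methoxyphenyl)-4-oxo-4H-chromen-8-yl]phenyl}prop-2-ynoate, via caesium arylpropiolate 12 (not isolated)
Conditions: CO2 (1 atm), AgI (cat.), Cs2CO3, DMF, 50 °C; then MeI, rt
Reagents that add atoms: carbon dioxide, O=C=O; iodomethane, CI
Why: Silver-catalysed C–H carboxylation of a terminal arylalkyne (the silver acetylide takes up CO2) followed by O-methylation of the caesium carboxylate in the same flask, which avoids organolithium bases that would attack the flavone carbonyl or metalate C3.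

Step 10
Reactants: 13 methyl 3-{4-(benzyloxy)-3-[5,7-bis(benzyloxy)-2-(4-methoxyphenyl)-4-oxo-4H-chromen-8-yl]phenyl}prop-2-ynoate; 14 3,5-bis(benzyloxy)phenol
Product: 15 methyl (2Z)-3-{4-(benzyloxy)-3-[5,7-bis(benzyloxy)-2-(4-methoxyphenyl)-4-oxo-4H-chromen-8-yl]phenyl}-3-[3,5-bis(benzyloxy)phenoxy]prop-2-enoate
Conditions: 14 (1.5 equiv), Cs2CO3 (0.5 equiv), DMF, 70 °C
Reagents that add atoms: none
Why: Ruhemann-type oxa-Michael addition of a phenoxide to an arylpropiolate, in which attack at the aryl-bearing β-carbon and anti protonation of the vinyl anion by excess phenol should place the aryloxy group cis to the ester (Z).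

Step 11
Reactants: 15 methyl (2Z)-3-{4-(benzyloxy)-3-[5,7-bis(benzyloxy)-2-(4-methoxyphenyl)-4-oxo-4H-chromen-8-yl]phenyl}-3-[3,5-bis(benzyloxy)phenoxy]prop-2-enoate
Product: 16 (2Z)-3-{4-(benzyloxy)-3-[5,7-bis(benzyloxy)-2-(4-methoxyphenyl)-4-oxo-4H-chromen-8-yl]phenyl}-3-[3,5-bis(benzyloxy)phenoxy]prop-2-enoic acid
Conditions: LiOH·H2O, THF/MeOH/H2O, rt; then 1 M HCl to pH 3, 0 °C
Reagents that add atoms: lithium hydroxide, [Li+].[OH-]
Why: Saponification of a β-aryloxycinnamate, the classical entry to β-aryloxycinnamic acids, run at room temperature so that the hindered donor-substituted β-carbon and the acacetin pyranone should not be attacked and the alkene geometry is retained.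

Step 12
Reactants: 16 (2Z)-3-{4-(benzyloxy)-3-[5,7-bis(benzyloxy)-2-(4-methoxyphenyl)-4-oxo-4H-chromen-8-yl]phenyl}-3-[3,5-bis(benzyloxy)phenoxy]prop-2-enoic acid
Product: 18 penta-O-benzyl podocarpusflavone A (5,7-bis(benzyloxy)-8-{2-(benzyloxy)-5-[5,7-bis(benzyloxy)-4-oxo-4H-chromen-2-yl]phenyl}-2-(4-methoxyphenyl)-4H-chromen-4-one), via mixed trifluoroacetic anhydride 17 (not isolated)
Conditions: (CF3CO)2O (2 equiv), CH2Cl2, 0 °C → rt; aq NaHCO3 quench
Reagents that add atoms: none
Why: Trifluoroacetic anhydride converts the acid into mixed anhydride 17, which ionises to a push–pull acylium ion (resonance form ArO+=C(Ar)–CH=C=O); the ortho carbon of the phenoxy ring attacks the acyl carbon and loss of a proton re-aromatises ring A to give the chromen-4-one. The closest known reaction is the Ruhemann-type flavone synthesis, an intramolecular Friedel–Crafts acylation of a β-aryloxycinnamic acid. The pyranone closes in 6-exo fashion at the acyl carbon (exo-trig on the anhydride, exo-dig on the free acylium ion) with O1–C2 already in place. No stereocentre is formed. The step needs site selectivity for the phenoxy ring: the Z geometry holds the acyl group beside it and away from the β-aryl ring (no indenone), its two ortho carbons are equivalent by symmetry, and each is ortho/para to three oxygens, so it should outcompete every other arene without a strong Lewis acid that would strip benzyl ethers. Any E isomer should still converge, because the ketene-like resonance form lowers the Cα–Cβ bond order and lets the activated species rotate into the reactive geometry.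

Step 13
Reactants: 18 penta-O-benzyl podocarpusflavone A
Product: 19 podocarpusflavone A (5,7-dihydroxy-8-[2-hydroxy-5-(5,7-dihydroxy-4-oxo-4H-chromen-2-yl)phenyl]-2-(4-methoxyphenyl)-4H-chromen-4-one)
Conditions: BCl3, pentamethylbenzene, CH2Cl2, −78 → 0 °C; then H2O
Reagents that add atoms: none
Why: Lewis-acid debenzylation with a cation scavenger, in which pentamethylbenzene traps the benzyl cations before they C-benzylate the electron-rich rings, the aryl methyl ether is not cleaved at low temperature, and the pyranone double bonds are not at risk as they would be under hydrogenation.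

**Compound list**
1 | 2,4,6-trihydroxyacetophenone | CC(=O)c1c(O)cc(O)cc1O | starting material
2 | 1-[2,4-bis(benzyloxy)-6-hydroxyphenyl]ethan-1-one | CC(=O)c1c(O)cc(OCc2ccccc2)cc1OCc1ccccc1 | intermediate
3 | 4-methoxybenzoyl chloride | COc1ccc(C(=O)Cl)cc1 | starting material
4 | 1-[2,4-bis(benzyloxy)-6-hydroxyphenyl]-3-(4-methoxyphenyl)propane-1,3-dione | COc1ccc(cc1)C(=O)CC(=O)c1c(O)cc(OCc2ccccc2)cc1OCc1ccccc1 | intermediate
5 | 5,7-bis(benzyloxy)-2-(4-methoxyphenyl)-4H-chromen-4-one | COc1ccc(cc1)-c1cc(=O)c2c(OCc3ccccc3)cc(OCc3ccccc3)cc2o1 | intermediate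
6 | 5,7-bis(benzyloxy)-8-iodo-2-(4-methoxyphenyl)-4H-chromen-4-one | COc1ccc(cc1)-c1cc(=O)c2c(OCc3ccccc3)cc(OCc3ccccc3)c(I)c2o1 | intermediate
7 | 3-bromo-4-hydroxybenzaldehyde | O=Cc1ccc(O)c(Br)c1 | starting material
8 | 4-(benzyloxy)-3-bromobenzaldehyde | O=Cc1ccc(OCc2ccccc2)c(Br)c1 | intermediate
9 | 4-(benzyloxy)-3-(4,4,5,5-tetramethyl-1,3,2-dioxaborolan-2-yl)benzaldehyde | O=Cc1ccc(OCc2ccccc2)c(c1)B1OC(C)(C)C(C)(C)O1 | intermediate
10 | 4-(benzyloxy)-3-[5,7-bis(benzyloxy)-2-(4-methoxyphenyl)-4-oxo-4H-chromen-8-yl]benzaldehyde | COc1ccc(cc1)-c1cc(=O)c2c(OCc3ccccc3)cc(OCc3ccccc3)c(-c3cc(C=O)ccc3OCc3ccccc3)c2o1 | intermediate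
11 | 5,7-bis(benzyloxy)-8-[2-(benzyloxy)-5-ethynylphenyl]-2-(4-methoxyphenyl)-4H-chromen-4-one | COc1ccc(cc1)-c1cc(=O)c2c(OCc3ccccc3)cc(OCc3ccccc3)c(-c3cc(C#C)ccc3OCc3ccccc3)c2o1 | intermediate
12 | caesium 3-{4-(benzyloxy)-3-[5,7-bis(benzyloxy)-2-(4-methoxyphenyl)-4-oxo-4H-chromen-8-yl]phenyl}prop-2-ynoate | [Cs+].[O-]C(=O)C#Cc1ccc(OCc2ccccc2)c(c1)-c1c(OCc2ccccc2)cc(OCc2ccccc2)c2c(=O)cc(oc12)-c1ccc(OC)cc1 | intermediate
13 | methyl 3-{4-(benzyloxy)-3-[5,7-bis(benzyloxy)-2-(4-methoxyphenyl)-4-oxo-4H-chromen-8-yl]phenyl}prop-2-ynoate | COC(=O)C#Cc1ccc(OCc2ccccc2)c(c1)-c1c(OCc2ccccc2)cc(OCc2ccccc2)c2c(=O)cc(oc12)-c1ccc(OC)cc1 | intermediate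
14 | 3,5-bis(benzyloxy)phenol | Oc1cc(OCc2ccccc2)cc(OCc2ccccc2)c1 | starting material
15 | methyl (2Z)-3-{4-(benzyloxy)-3-[5,7-bis(benzyloxy)-2-(4-methoxyphenyl)-4-oxo-4H-chromen-8-yl]phenyl}-3-[3,5-bis(benzyloxy)phenoxy]prop-2-enoate | COC(=O)/C=C(\Oc1cc(OCc2ccccc2)cc(OCc2ccccc2)c1)c1ccc(OCc2ccccc2)c(c1)-c1c(OCc2ccccc2)cc(OCc2ccccc2)c2c(=O)cc(oc12)-c1ccc(OC)cc1 | intermediate
16 | (2Z)-3-{4-(benzyloxy)-3-[5,7-bis(benzyloxy)-2-(4-methoxyphenyl)-4-oxo-4H-chromen-8-yl]phenyl}-3-[3,5-bis(benzyloxy)phenoxy]prop-2-enoic acid | OC(=O)/C=C(\Oc1cc(OCc2ccccc2)cc(OCc2ccccc2)c1)c1ccc(OCc2ccccc2)c(c1)-c1c(OCc2ccccc2)cc(OCc2ccccc2)c2c(=O)cc(oc12)-c1ccc(OC)cc1 | intermediate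
17 | mixed anhydride of acid 16 and trifluoroacetic acid | FC(F)(F)C(=O)OC(=O)/C=C(\Oc1cc(OCc2ccccc2)cc(OCc2ccccc2)c1)c1ccc(OCc2ccccc2)c(c1)-c1c(OCc2ccccc2)cc(OCc2ccccc2)c2c(=O)cc(oc12)-c1ccc(OC)cc1 | intermediate
18 | penta-O-benzyl podocarpusflavone A | COc1ccc(-c2cc(=O)c3c(OCc4ccccc4)cc(OCc4ccccc4)c(-c4cc(-c5cc(=O)c6c(OCc7ccccc7)cc(OCc7ccccc7)cc6o5)ccc4OCc4ccccc4)c3o2)cc1 | intermediate
19 | podocarpusflavone A | COc1ccc(-c2cc(=O)c3c(O)cc(O)c(-c4cc(-c5cc(=O)c6c(O)cc(O)cc6o5)ccc4O)c3o2)cc1 | target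

**Count**
Total step count: 13. Longest linear sequence: 11 steps (steps 1–4 and 7–13, from 1); the boronate branch (steps 5–6) joins at step 7.

**Steps most likely to fail**

Step 10. The para-benzyloxy group lowers the electrophilicity of the β-carbon of 13, so the conjugate addition may be slow or incomplete. At the temperature then required the phenoxide may open the acacetin pyranone. The fallback moves the addition ahead of the biaryl coupling, onto a fragment that tolerates forcing conditions. It sets out from bromoaldehyde 8. Ohira–Bestmann homologation would give 1-(benzyloxy)-2-bromo-4-ethynylbenzene F1. Deprotonation with LiN(SiMe3)2 at −78 °C and trapping with methyl chloroformate would give methyl 3-[4-(benzyloxy)-3-bromophenyl]prop-2-ynoate F2. Heating F2 with phenol 14 and Cs2CO3 in DMSO at 100–120 °C would give methyl (2Z)-3-[4-(benzyloxy)-3-bromophenyl]-3-[3,5-bis(benzyloxy)phenoxy]prop-2-enoate F3. Miyaura borylation (B2pin2, Pd(dppf)Cl2, KOAc) would give methyl (2Z)-3-[4-(benzyloxy)-3-(4,4,5,5-tetramethyl-1,3,2-dioxaborolan-2-yl)phenyl]-3-[3,5-bis(benzyloxy)phenoxy]prop-2-enoate F4. Suzuki coupling of F4 with iodide 6 under the conditions of step 7 comes back to the route at ester 15.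

Step 12. The mixed anhydride may be consumed by intermolecular trifluoroacetylation of the electron-rich phenoxy ring, the liberated acid may remove or shift benzyl groups, or an E-configured precursor may fail to isomerise and cyclise. The fallback closes the same pyranone at oxygen and sets out from aldehyde 10 and acetophenone 2. Claisen–Schmidt condensation (KOH, EtOH/THF, rt) would give (2E)-1-[2,4-bis(benzyloxy)-6-hydroxyphenyl]-3-{4-(benzyloxy)-3-[5,7-bis(benzyloxy)-2-(4-methoxyphenyl)-4-oxo-4H-chromen-8-yl]phenyl}prop-2-en-1-one F5. Oxidative cyclisation of F5 with catalytic I2 in DMSO at 120 °C returns to the route at pentabenzyl ether 18. Partial loss of a 5-O-benzyl group there would be harmless, since step 13 removes all benzyl ethers.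

Step 11. Hydroxide may add to the β-carbon and expel the phenoxide, or open the acacetin pyranone, before the sluggish push–pull ester is cleaved. The fallback releases the acid without hydroxide from an allyl ester and sets out from alkyne 11. Carboxylation as in step 9, with caesium salt 12 quenched by allyl bromide, would give prop-2-en-1-yl 3-{4-(benzyloxy)-3-[5,7-bis(benzyloxy)-2-(4-methoxyphenyl)-4-oxo-4H-chromen-8-yl]phenyl}prop-2-ynoate F6. Addition of phenol 14 as in step 10 would give prop-2-en-1-yl (2Z)-3-{4-(benzyloxy)-3-[5,7-bis(benzyloxy)-2-(4-methoxyphenyl)-4-oxo-4H-chromen-8-yl]phenyl}-3-[3,5-bis(benzyloxy)phenoxy]prop-2-enoate F7. Allyl transfer to sodium p-toluenesulfinate with Pd(PPh3)4 (cat.) in THF/MeOH at rt, followed by mild acidification, comes back to the route at acid 16.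

**Further compounds**
F1 | step 10 | 1-(benzyloxy)-2-bromo-4-ethynylbenzene | C#Cc1ccc(OCc2ccccc2)c(Br)c1
F2 | step 10 | methyl 3-[4-(benzyloxy)-3-bromophenyl]prop-2-ynoate | COC(=O)C#Cc1ccc(OCc2ccccc2)c(Br)c1
F3 | step 10 | methyl (2Z)-3-[4-(benzyloxy)-3-bromophenyl]-3-[3,5-bis(benzyloxy)phenoxy]prop-2-enoate | COC(=O)/C=C(\Oc1cc(OCc2ccccc2)cc(OCc2ccccc2)c1)c1ccc(OCc2ccccc2)c(Br)c1
F4 | step 10 | methyl (2Z)-3-[4-(benzyloxy)-3-(4,4,5,5-tetramethyl-1,3,2-dioxaborolan-2-yl)phenyl]-3-[3,5-bis(benzyloxy)phenoxy]prop-2-enoate | COC(=O)/C=C(\Oc1cc(OCc2ccccc2)cc(OCc2ccccc2)c1)c1ccc(OCc2ccccc2)c(c1)B1OC(C)(C)C(C)(C)O1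
F5 | step 12 | (2E)-1-[2,4-bis(benzyloxy)-6-hydroxyphenyl]-3-{4-(benzyloxy)-3-[5,7-bis(benzyloxy)-2-(4-methoxyphenyl)-4-oxo-4H-chromen-8-yl]phenyl}prop-2-en-1-one | O=C(/C=C/c1ccc(OCc2ccccc2)c(c1)-c1c(OCc2ccccc2)cc(OCc2ccccc2)c2c(=O)cc(oc12)-c1ccc(OC)cc1)c1c(O)cc(OCc2ccccc2)cc1OCc1ccccc1
F6 | step 11 | prop-2-en-1-yl 3-{4-(benzyloxy)-3-[5,7-bis(benzyloxy)-2-(4-methoxyphenyl)-4-oxo-4H-chromen-8-yl]phenyl}prop-2-ynoate | C=CCOC(=O)C#Cc1ccc(OCc2ccccc2)c(c1)-c1c(OCc2ccccc2)cc(OCc2ccccc2)c2c(=O)cc(oc12)-c1ccc(OC)cc1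
F7 | step 11 | prop-2-en-1-yl (2Z)-3-{4-(benzyloxy)-3-[5,7-bis(benzyloxy)-2-(4-methoxyphenyl)-4-oxo-4H-chromen-8-yl]phenyl}-3-[3,5-bis(benzyloxy)phenoxy]prop-2-enoate | C=CCOC(=O)/C=C(\Oc1cc(OCc2ccccc2)cc(OCc2ccccc2)c1)c1ccc(OCc2ccccc2)c(c1)-c1c(OCc2ccccc2)cc(OCc2ccccc2)c2c(=O)cc(oc12)-c1ccc(OC)cc1
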